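**Retrosynthetic overview**
- The target is cut at the left-hand O–C(Me)2/aryl–CH2 bonds: an acylphloroglucinol plus one C5 alkenol; this dihydropyran ring is closed last.
- The acylphloroglucinol is cut at the aryl–C(=O) bond: phloroglucinol (from resorcinol by meta C–H borylation/oxidation) plus a 3-(chroman-6-yl)propanoic acid.
- The chroman acid comes from a spiro[oxolane-cyclohexadienone] and a C3 β-lithio carboxylate: 1,2-addition, then a cationic 1,2-C shift expands the oxolane to the chroman and re-forms the benzene ring.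
- The spiro dienone comes from oxidative dearomatisation of a para-(3-hydroxy-3-methylbutyl)phenol, itself made from 4-iodophenol and the same C5 alkenol.
- Ring order: spiro oxolane, then right-hand chroman (ring expansion with re-aromatisation), then left-hand dihydropyran. Both benzene rings come from the phenolic starting materials.

Assumption: the target SMILES has no stereocentre (the molecule is achiral), so no stereocontrol is needed; the one cis/trans intermediate (9) converges to a single product.

**Step 1**
Reactants: 1 4-iodophenol; 2 2-methylbut-3-en-2-ol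
Product: 4 4-(3-hydroxy-3-methylbutyl)phenol, via (E)-4-(3-hydroxy-3-methylbut-1-en-1-yl)phenol 3 (not isolated)
Conditions: Pd(OAc)2 (1 mol %), Et3N (1.5 equiv), DMF, 90 °C; then 10 % Pd/C, H2 (1 atm), 25 °C, same pot
Reagents that add atoms: none
Why: Mizoroki–Heck arylation of the terminal alkene (β-hydride elimination is possible only toward the benzylic carbon, so a single (E)-styrene forms), followed by catalytic hydrogenation of that C=C in the same pot; no stereocentre is created.

**Step 2**
Reactants: 4 4-(3-hydroxy-3-methylbutyl)phenol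
Product: 5 2,2-dimethyl-1-oxaspiro[4.5]deca-6,9-dien-8-one
Conditions: PhI(OAc)2 (1.1 equiv), CH2Cl2–HFIP (4:1), 0 °C
Reagents that add atoms: none
Why: Hypervalent-iodine oxidative dearomatisation of a para-alkylphenol; the phenoxenium-type intermediate is trapped 5-exo at the para carbon by the tethered tertiary alcohol, giving the achiral spiro ether dienone (a known reaction class for 4-(3-hydroxyalkyl)phenols).

**Step 3**
Reactants: 5 2,2-dimethyl-1-oxaspiro[4.5]deca-6,9-dien-8-one; 6 3-bromopropanoic acid
Product: 10 3-(2,2-dimethyl-3,4-dihydro-2H-chromen-6-yl)propanoic acid, via lithium 3-bromopropanoate 7 (not isolated), via lithium 3-lithiopropanoate 8 (not isolated), via spiro dienol acid 9 (not isolated)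
Conditions: 6 (1.5 equiv), n-BuLi (1.5 equiv), THF, −78 °C; lithium naphthalenide (3.0 equiv, stock solution), −78 °C; add 5, −78 → −40 °C; then TFA (excess), CH2Cl2, 0 °C → rt
Reagents that add atoms: n-butyllithium, CCCC[Li]; lithium naphthalenide, [Li+].[CH-]1C=C[CH]c2ccccc12 (both supply only the lithium of 7, 8 and the salt form of 9; nothing from them remains in 10)
Why: Proposed new method: the β-lithio carboxylate 8 (a known homoenolate-type dianion) adds 1,2 to the non-enolisable cross-conjugated ketone of 5, and on acidification the tertiary, doubly allylic C8–OH of 9 (or its spiro-lactone) ionises to a cyclohexadienyl cation whose neighbouring spiro carbon cannot lose a proton, so the oxolane CH2 undergoes a 1,2-shift to the adjacent cationic ring carbon (carbon migrates, not oxygen, because this leaves an oxocarbenium ion), expanding the five-membered ether to the six-membered pyran, and proton loss aromatises to the 6-substituted chroman with the side chain para to the ring oxygen; the closest known reactions are the acid-catalysed dienone–phenol rearrangement of 1-oxaspiro[4.5]deca-6,9-dien-8-ones to chroman-6-ols and the dienol–benzene rearrangement of 4,4-dialkylcyclohexa-2,5-dienols, neither of which has been shown for oxaspiro dienols or as a one-flask addition/ring expansion.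

**Step 4**
Reactants: 11 resorcinol (benzene-1,3-diol)
Product: 15 phloroglucinol (benzene-1,3,5-triol), via 1,3-bis(trimethylsilyloxy)benzene 12 (not isolated), via 5-Bpin bis(silyl ether) 13 (not isolated), via 3,5-bis(trimethylsilyloxy)phenol 14 (not isolated)
Conditions: HMDS (1.1 equiv), TMSCl (cat.), 110 °C, then evaporate; [Ir(OMe)(cod)]2 (1.5 mol %), dtbpy (3 mol %), HBpin (1.5 equiv), THF, 80 °C; then 30 % H2O2, NaHCO3 (cat.), THF–H2O, 0 °C → rt; 1 M HCl (cat.), all under N2
Reagents that add atoms: hexamethyldisilazane, C[Si](C)(C)N[Si](C)(C)C (SiMe3 of 12–14); pinacolborane, CC1(C)OBOC1(C)C (Bpin of 13); hydrogen peroxide, OO (the new oxygen of 14 and 15)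
Why: In situ O-silylation, then sterically controlled iridium-catalysed C–H borylation (C5 is the only C–H not ortho to a substituent), then oxidation of the C–B bond and hydrolysis of the silyl ethers gives the 1,3,5-triol (one-pot C–H borylation/oxidation, well established for 1,3-dioxygenated benzenes).

**Step 5**
Reactants: 10 3-(2,2-dimethyl-3,4-dihydro-2H-chromen-6-yl)propanoic acid; 15 phloroglucinol
Product: 16 3-(2,2-dimethyl-3,4-dihydro-2H-chromen-6-yl)-1-(2,4,6-trihydroxyphenyl)propan-1-one
Conditions: 15 (2 equiv), BF3·OEt2 (neat, as solvent), 85 °C; aq. NaOAc work-up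
Reagents that add atoms: none
Why: BF3-mediated Friedel–Crafts C-acylation of the symmetric, highly nucleophilic triol with the free acid (the standard acylphloroglucinol synthesis); all three ring positions are equivalent, the first acyl group deactivates the ring toward a second, and the chroman ring of 10 is far less nucleophilic.

**Step 6**
Reactants: 16 3-(2,2-dimethyl-3,4-dihydro-2H-chromen-6-yl)-1-(2,4,6-trihydroxyphenyl)propan-1-one; 2 2-methylbut-3-en-2-ol
Product: 18 1-(5,7-dihydroxy-2,2-dimethyl-3,4-dihydro-2H-chromen-6-yl)-3-(2,2-dimethyl-3,4-dihydro-2H-chromen-6-yl)propan-1-one (target), via 3-C-prenyl ketone 17 (not isolated)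
Conditions: 2 (1.1 equiv), BF3·OEt2 (0.3 equiv), 1,4-dioxane, 25 → 50 °C
Reagents that add atoms: none
Why: Acid-catalysed Friedel–Crafts C-prenylation by the tertiary allyl cation from 2 at one of the two equivalent free ring positions, then Markovnikov hydroalkoxylation of the prenyl group by the adjacent non-chelated 4-OH (para to the carbonyl) closes the 2,2-dimethyldihydropyran as the 6-acyl-5,7-dihydroxychroman; no stereocentre is formed.

**Compound list**
1 | 4-iodophenol | Oc1ccc(I)cc1 | starting material
2 | 2-methylbut-3-en-2-ol | CC(C)(O)C=C | starting material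
3 | (E)-4-(3-hydroxy-3-methylbut-1-en-1-yl)phenol | CC(C)(O)/C=C/c1ccc(O)cc1 | intermediate (not isolated)
4 | 4-(3-hydroxy-3-methylbutyl)phenol | CC(C)(O)CCc1ccc(O)cc1 | intermediate
5 | 2,2-dimethyl-1-oxaspiro[4.5]deca-6,9-dien-8-one | CC1(C)CCC2(O1)C=CC(=O)C=C2 | intermediate
6 | 3-bromopropanoic acid | OC(=O)CCBr | starting material
7 | lithium 3-bromopropanoate | [Li]OC(=O)CCBr | intermediate (not isolated)
8 | lithium 3-lithiopropanoate | [Li]CCC(=O)O[Li] | intermediate (not isolated)
9 | 3-(8-hydroxy-2,2-dimethyl-1-oxaspiro[4.5]deca-6,9-dien-8-yl)propanoic acid (cis/trans mixture, formed as its dilithium salt) | CC1(C)CCC2(O1)C=CC(O)(CCC(=O)O)C=C2 | intermediate (not isolated)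
10 | 3-(2,2-dimethyl-3,4-dihydro-2H-chromen-6-yl)propanoic acid | CC1(C)CCc2cc(CCC(=O)O)ccc2O1 | intermediate
11 | resorcinol (benzene-1,3-diol) | Oc1cccc(O)c1 | starting material
12 | 1,3-bis(trimethylsilyloxy)benzene | C[Si](C)(C)Oc1cccc(O[Si](C)(C)C)c1 | intermediate (not isolated)
13 | 2-[3,5-bis(trimethylsilyloxy)phenyl]-4,4,5,5-tetramethyl-1,3,2-dioxaborolane | CC1(C)OB(OC1(C)C)c1cc(O[Si](C)(C)C)cc(O[Si](C)(C)C)c1 | intermediate (not isolated)
14 | 3,5-bis(trimethylsilyloxy)phenol | C[Si](C)(C)Oc1cc(O)cc(O[Si](C)(C)C)c1 | intermediate (not isolated)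
15 | phloroglucinol (benzene-1,3,5-triol) | Oc1cc(O)cc(O)c1 | intermediate
16 | 3-(2,2-dimethyl-3,4-dihydro-2H-chromen-6-yl)-1-(2,4,6-trihydroxyphenyl)propan-1-one | CC1(C)CCc2cc(CCC(=O)c3c(O)cc(O)cc3O)ccc2O1 | intermediate
17 | 3-(2,2-dimethyl-3,4-dihydro-2H-chromen-6-yl)-1-[2,4,6-trihydroxy-3-(3-methylbut-2-en-1-yl)phenyl]propan-1-one | CC(C)=CCc1c(O)cc(O)c(C(=O)CCc2ccc3OC(C)(C)CCc3c2)c1O | intermediate (not isolated)
18 | 1-(5,7-dihydroxy-2,2-dimethyl-3,4-dihydro-2H-chromen-6-yl)-3-(2,2-dimethyl-3,4-dihydro-2H-chromen-6-yl)propan-1-one | CC1(C)CCc2cc(CCC(=O)c3c(O)cc4c(c3O)CCC(C)(C)O4)ccc2O1 | target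

**Total step count:** 6. **Longest linear sequence:** 5 steps (1 → 2 → 3 → 5 → 6); step 4 is the side branch.

**Three steps most likely to fail**

Step 3 (the proposed new ring expansion). Risks: oxygen instead of carbon migration would give the 7-substituted isomer, and electron transfer from the dianion or residual naphthalenide could re-aromatise the dienone to 4. The fallback uses known chemistry, sets out from 5 and returns at 10. Acid treatment of 5 (TFA or BF3·OEt2, CH2Cl2) effects the established dienone–phenol rearrangement, also a 1,2-C shift ring expansion, to 2,2-dimethyl-3,4-dihydro-2H-chromen-6-ol F1. Tf2O/pyridine converts it into 2,2-dimethyl-3,4-dihydro-2H-chromen-6-yl trifluoromethanesulfonate F2. A Heck reaction with acrylic acid (Pd(OAc)2, dppp, Et3N, DMF, 100 °C) gives (E)-3-(2,2-dimethyl-3,4-dihydro-2H-chromen-6-yl)prop-2-enoic acid F3, and hydrogenation (H2, Pd/C) gives 10.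

Step 4 (three operations in one pot). Risks: loss of the silyl ethers before borylation would erode the C5 selectivity, and the electron-rich triol can be over-oxidised. The fallback installs the third oxygen after acylation, sets out from 11 (together with 10) and returns at 16, by-passing 15. BF3·OEt2-mediated acylation of resorcinol with 10 gives 1-(2,4-dihydroxyphenyl)-3-(2,2-dimethyl-3,4-dihydro-2H-chromen-6-yl)propan-1-one F4. Under ketone-directed palladium-catalysed ortho C–H oxygenation (Pd(OAc)2 cat., K2S2O8, TFA/TFAA, 60 °C) the phenols are masked in the flask as the bis(trifluoroacetate) F5. The only free position ortho to the carbonyl is then trifluoroacetoxylated to the tris(trifluoroacetate) F6, and aqueous NaHCO3/MeOH work-up frees the three phenols to give 16.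

Step 6 (regio- and chemoselectivity). Risks: ring closure on the chelated 2-OH would give the 8-acyl isomer, and a second prenylation is possible. The fallback fixes the ring oxygen before the C–C bond is made, sets out from 16 and returns at 18. Selective O-alkylation of the non-chelated, most acidic 4-OH with 3-chloro-3-methylbut-1-yne (K2CO3, KI, CuI cat., acetone, reflux) gives 1-[2,6-dihydroxy-4-(2-methylbut-3-yn-2-yloxy)phenyl]-3-(2,2-dimethyl-3,4-dihydro-2H-chromen-6-yl)propan-1-one F7. Heating (N,N-diethylaniline, 150 °C) brings about the aryl propargyl ether rearrangement and cyclisation onto either equivalent ortho carbon to give 1-(5,7-dihydroxy-2,2-dimethyl-2H-chromen-6-yl)-3-(2,2-dimethyl-3,4-dihydro-2H-chromen-6-yl)propan-1-one F8. Hydrogenation (H2, Pd/C, EtOAc) saturates the chromene C3=C4 bond to give 18.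

**Further compounds**
F1 | step 3 | 2,2-dimethyl-3,4-dihydro-2H-chromen-6-ol | CC1(C)CCc2cc(O)ccc2O1
F2 | step 3 | 2,2-dimethyl-3,4-dihydro-2H-chromen-6-yl trifluoromethanesulfonate | CC1(C)CCc2cc(OS(=O)(=O)C(F)(F)F)ccc2O1
F3 | step 3 | (E)-3-(2,2-dimethyl-3,4-dihydro-2H-chromen-6-yl)prop-2-enoic acid | CC1(C)CCc2cc(/C=C/C(=O)O)ccc2O1
F4 | step 4 | 1-(2,4-dihydroxyphenyl)-3-(2,2-dimethyl-3,4-dihydro-2H-chromen-6-yl)propan-1-one | CC1(C)CCc2cc(CCC(=O)c3ccc(O)cc3O)ccc2O1
F5 | step 4 | 4-[3-(2,2-dimethyl-3,4-dihydro-2H-chromen-6-yl)propanoyl]-1,3-phenylene bis(trifluoroacetate) | CC1(C)CCc2cc(CCC(=O)c3ccc(OC(=O)C(F)(F)F)cc3OC(=O)C(F)(F)F)ccc2O1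
F6 | step 4 | 2-[3-(2,2-dimethyl-3,4-dihydro-2H-chromen-6-yl)propanoyl]benzene-1,3,5-triyl tris(trifluoroacetate) | CC1(C)CCc2cc(CCC(=O)c3c(OC(=O)C(F)(F)F)cc(OC(=O)C(F)(F)F)cc3OC(=O)C(F)(F)F)ccc2O1
F7 | step 6 | 1-[2,6-dihydroxy-4-(2-methylbut-3-yn-2-yloxy)phenyl]-3-(2,2-dimethyl-3,4-dihydro-2H-chromen-6-yl)propan-1-one | CC1(C)CCc2cc(CCC(=O)c3c(O)cc(OC(C)(C)C#C)cc3O)ccc2O1
F8 | step 6 | 1-(5,7-dihydroxy-2,2-dimethyl-2H-chromen-6-yl)-3-(2,2-dimethyl-3,4-dihydro-2H-chromen-6-yl)propan-1-one | CC1(C)CCc2cc(CCC(=O)c3c(O)cc4c(c3O)C=CC(C)(C)O4)ccc2O1
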